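**Retrosynthetic overview**
1. The only ring (the furan) is formed last: target 10 ⇐ 1,2‑allenyl ketone 9 by Ag(I) cycloisomerisation (O–C2 bond).
2. 9 ⇐ α‑hydroxy β,γ‑ynone 7 + trimethyl orthoacetate 8 by ortho‑ester Claisen [3,3] shift (C–CH2CO2Me bond). This is the proposed new step.
3. 7 ⇐ Weinreb amide 5 + n‑C16H33MgBr (from 6).
4. 5 ⇐ hydroxy ester 3 ⇐ ethyl glyoxylate 1 + ethynylmagnesium bromide 2.

Assumption: the target, methyl 2‑(5‑hexadecylfuran‑2‑yl)acetate, has no stereocentre, so there is no enantiomer to control. Intermediates 3, 5, 7 and 9 are racemic, and their stereo-elements are destroyed by step 5.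

**Step 1**
Reactants: 1 ethyl glyoxylate (freshly depolymerised); 2 ethynylmagnesium bromide
Product: 3 ethyl 2‑hydroxybut‑3‑ynoate (racemic)
Conditions: 2 (1.05 equiv, 0.5 M in THF), THF, −78 → −40 °C; sat. NH4Cl
Reagents that add atoms: ethynylmagnesium bromide (2), C#C[Mg]Br
Why: Grignard 1,2‑addition to the non‑enolisable, highly electrophilic aldehyde leaves the ester untouched at low temperature, and the new carbinol centre is racemic and later becomes sp2.

**Step 2**
Reactants: 3; 4 N,O‑dimethylhydroxylamine hydrochloride
Product: 5 2‑hydroxy‑N‑methoxy‑N‑methylbut‑3‑ynamide (racemic)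
Conditions: 4 (3 equiv), AlMe3 (4 equiv), CH2Cl2, 0 → 23 °C; Rochelle salt work‑up
Reagents that add atoms: N,O‑dimethylhydroxylamine hydrochloride (4), CNOC.Cl
Why: Weinreb aminolysis of the ester by the dimethylaluminium amide, with the free OH carried as its aluminium alkoxide (as in lactone openings) and a non‑basic medium that avoids propargyl–allenyl isomerisation.

**Step 3**
Reactants: 5; 6 1‑bromohexadecane (converted in situ to hexadecylmagnesium bromide)
Product: 7 3‑hydroxyicos‑1‑yn‑4‑one (racemic)
Conditions: 6, Mg, THF, 50 °C → C16H33MgBr (3.5 equiv); add 5, THF, −10 → 20 °C; cold 1 M citric acid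
Reagents that add atoms: 1‑bromohexadecane (6), CCCCCCCCCCCCCCCCBr (delivers n‑C16H33 as its Grignard)
Why: Weinreb ketone synthesis, in which the chelated tetrahedral intermediate stops at the ketone, two equivalents of Grignard are consumed by O–H and ≡C–H, and the acidic quench protects the base‑sensitive α‑hydroxy ynone.

**Step 4 (key step)**
Reactants: 7; 8 trimethyl orthoacetate
Product: 9 methyl 6‑oxodocosa‑3,4‑dienoate (racemic allene; used crude)
Conditions: 8 (6 equiv), EtCO2H (10 mol %), PhMe, 105 °C, −MeOH (distil), 3–6 h; cool, evaporate PhMe and excess 8 under vacuum, no base wash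
Reagents that add atoms: trimethyl orthoacetate (8), CC(OC)(OC)OC (supplies CH2CO2Me)
Why: Proposed new method: an ortho‑ester (Johnson–)Claisen rearrangement on a 1‑acylpropargylic alcohol, in which acid‑catalysed exchange of the propargylic OH of 7 into 8 and loss of MeOH gives the mixed ketene acetal CH2=C(OMe)–O–CH(COR)–C≡CH, whose [3,3] shift onto the terminal alkyne carbon forms the C–CH2CO2Me bond and delivers the conjugated allenyl ketone 9 with regiochemistry fixed by the sigmatropic geometry; the closest known reaction type is the Johnson–Claisen rearrangement of simple propargylic alcohols to β‑allenic esters, and to my knowledge it has not been shown on an α‑hydroxy β,γ‑ynone, where ketone ketalisation and α‑ketol isomerisation compete.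

**Step 5**
Reactants: 9 (crude from step 4)
Product: 10 methyl 2‑(5‑hexadecylfuran‑2‑yl)acetate
Conditions: AgNO3 (10 mol %), acetone, 23 °C, dark, 1–3 h; filter through silica
Reagents that add atoms: none
Why: Ag(I)‑catalysed cycloisomerisation of a 1,2‑allenyl ketone to a furan, in which silver activates the distal allene C=C, the ketone oxygen closes 5‑endo onto the CH2CO2Me‑bearing terminus, and proton loss/protodemetalation aromatises to the 2,5‑disubstituted furan with no stereocentre remaining.

**Compound list**
1 | ethyl glyoxylate | CCOC(=O)C=O | starting material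
2 | ethynylmagnesium bromide | C#C[Mg]Br | starting material
3 | ethyl 2‑hydroxybut‑3‑ynoate (racemic) | CCOC(=O)C(O)C#C | intermediate
4 | N,O‑dimethylhydroxylamine hydrochloride | CNOC.Cl | starting material
5 | 2‑hydroxy‑N‑methoxy‑N‑methylbut‑3‑ynamide (racemic) | CON(C)C(=O)C(O)C#C | intermediate
6 | 1‑bromohexadecane | CCCCCCCCCCCCCCCCBr | starting material
7 | 3‑hydroxyicos‑1‑yn‑4‑one (racemic) | CCCCCCCCCCCCCCCCC(=O)C(O)C#C | intermediate
8 | trimethyl orthoacetate | CC(OC)(OC)OC | starting material
9 | methyl 6‑oxodocosa‑3,4‑dienoate (racemic allene) | COC(=O)CC=C=CC(=O)CCCCCCCCCCCCCCCC | intermediate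
10 | methyl 2‑(5‑hexadecylfuran‑2‑yl)acetate (achiral) | CCCCCCCCCCCCCCCCc1ccc(CC(=O)OC)o1 | target

**Totals**
Total steps: 5. Longest linear sequence: 5 (1 → 3 → 5 → 7 → 9 → 10).

**Steps most likely to fail, with fallbacks**
1. Step 4 (proposed new step). Risks: the ortho ester may ketalise the ketone, the α‑ketol may isomerise, MeOH may add to allenone 9, or 9 may isomerise to the conjugated dienone or degrade at 105 °C. Fallback (known chemistry, different disconnection): Sonogashira acylation of methyl pent‑4‑ynoate with heptadecanoyl chloride (PdCl2(PPh3)2, CuI, Et3N) to give methyl 6‑oxodocos‑4‑ynoate, then CuI/Et3N/DMA (100 °C) cycloisomerisation of the alkynyl ketone (through 9 formed in situ) to 10.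
2. Step 3. Risks: sluggish addition to the aggregated, doubly deprotonated amide, and base sensitivity of 7. Fallback (acyl‑anion approach): alkylate 1,3‑dithiane with 6, lithiate the 2‑hexadecyl‑1,3‑dithiane and add it to 3‑(trimethylsilyl)propynal, then remove TMS (K2CO3/MeOH) and the dithiane (MeI, CaCO3, aq. MeCN) to reach 7.
3. Step 2. Risks: incomplete amidation or isomerisation of the propargylic α‑hydroxy ester. Fallback (reverse the order): cleave N,N'‑dimethoxy‑N,N'‑dimethyltartramide with periodate to N‑methoxy‑N‑methylglyoxylamide and add 2 to its aldehyde, giving 5 directly.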